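(The runs are calculated with constants of no real substance; noise was put on by code.)

It was impossible for the uncatalysed product to fall in the south-west flask, since none of the steps thought possible uses it up, so what is asked is how much stands at 10 d.

| setting | south-west | north-west | flask |
|---|---|---|---|
| starting material | 0.54 M | 0.54 M | 0.54 M |
| partner | 3 equiv | 1.5 equiv | 3.00 equiv |
| second substrate | 1 equiv | 1 equiv | 1.00 equiv |
| free catalyst | 0.5 mol% | 0.5 mol% | 0.5 mol% |
| remark | the very flask that is asked about, followed so far | run made earlier |  |
| time |  |  | 10 d |

- south-west (time / d: uncatalysed product / %, target / %): 2.50: 5.0, 58.5; 3.00: 4.7, 57.5; 4.00: 5.6, 57.8
- north-west (time / d: uncatalysed product / %, target / %): 2.50: 2.7, 34.0; 3.00: 3.0, 35.8; 4.00: 3.8, 34.2; 5.00: 3.7, 33.6; 6.00: 6.0, 33.8; 8.00: 6.8, 33.0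

(standard deviation of a reading: 1 percentage point)

- the moment within 10 d at which there is most uncatalysed product
- the amount of uncatalysed product, in percent of the starting material charged, at that time

- the analysis behind the earlier runs scatters by 1 percentage point, standard deviation
- steps thought possible: starting material + partner + free catalyst -> free catalyst + target; second substrate + partner + free catalyst -> free catalyst + second product; starting material + partner -> uncatalysed product; free catalyst -> spent catalyst

Target stays flat from the first reading in both runs, so I read the later rise of uncatalysed product as the step of starting material with partner. In the north-west run it rose by 0.00745 /d of the charge, with 62.7% of the starting material left at 5.00 d. I divided that rise by the fraction of starting material left and the equivalents of partner left, and called the result the background figure. The balance of partner needs what second substrate took, which nobody measured.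

If it took none, the north-west run kept 1.13 equivalents. The south-west flask at 4.00 d, with 36.6% of its starting material and 2.37 equivalents, would then gain 0.00914 /d. If all of it reacted, the north-west run kept 0.127 and the south-west flask 1.37, and the gain would be 0.0468 /d. That means 7 percentage points across the south-west readings, which moved 0.6 points. So I put the south-west flask between the two versions.

I let second substrate take as much partner as target did. That leaves 0.791 in the north-west run, so the background figure is 0.0150 /d. The south-west flask then gains 0.00984 /d, which gives 11.5% at 10 d.

The forecast, “assuming the second substrate reacts about as fast as the starting material”, said 11.5% at 10 d.

The flask gave 14.3% at 10.0 d, 2.8 points above the forecast's figure.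

    starting material + partner + free catalyst → free catalyst + target (k = 23.0 /M²/h)
    second substrate + partner + free catalyst → free catalyst + second product (k = 30.0 /M²/h)
    starting material + partner → uncatalysed product (k = 0.00180 /M/h)
    free catalyst → spent catalyst (k = 0.0810 /h)

At 5.00 d partner stood at 54.7% of its charge, 1.64 equivalents, between my two versions. In the neighbour flask with 0.12 mol% of free catalyst, starting material ended at 44.6% and partner at 71.7% of its charge. The background figure, on the means of start and end, gives 28.0% over 10 d, and that flask holds 32.6%.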